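## Analysis of the target

The target is a daucane-type hydroazulene: a cyclopentane C4–C5–C6–C7–C8 is fused along C4–C8 to a cycloheptene C1(Me)=C2–C3–C4–C8–C9–C10, and C9 carries a 4-hydroxybenzoate (this numbering is used throughout). It has five stereocentres: the quaternary C4 (methyl), C5 (secondary hydroxyl), C7 (tertiary hydroxyl and isopropyl), the ring-fusion carbon C8 (hydrogen) and C9 (ester oxygen). Calling the face of the C4 methyl group β, the C5 and C7 hydroxyls are also β, while the isopropyl group, the C8 hydrogen and the C9 oxygen are α; the rings are therefore trans-fused and the C7 and C9 oxygens are 1,3-anti. Sensitive points are the aryl ester next to a free tertiary alcohol, the phenol, and above all the C1=C2 double bond, which is β,γ to C9 and can slip into conjugation whenever C9 is a ketone. The difficulty lies in three adjacent, heavily substituted carbons (C4, C8, C7), in a ring-fusion hydrogen on the face shared with the isopropyl group, and in a trisubstituted alkene whose position must not drift. The strategy rests on one feature: C1(Me)=C2 lies between the methylenes C10 and C3, so it can be read as an alkyne (propyne, used here with a removable silyl cap). C3 sits on the quaternary C4 and can first be tied to C8 as a cyclopropane, which makes C8–C9–C10 a 1-oxyvinyl group on that cyclopropane. A vinylcyclopropane and an alkyne are the two halves of a (5+2) cycloaddition, which closes the seven-membered ring with the alkene already in its place.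

## Retrosynthetic reasoning

**22 to 21 to 20.** The last operations form no C–C bonds. 22 is traced to 21, in which the C5 hydroxyl and the phenol are silyl ethers that one fluoride treatment removes. 21 is traced to 20, which carries a trimethylsilyl group on C2. That C–Si bond is cut here because the silyl group steers the alkyne in the key step; the forward reaction must replace it by hydrogen at the same carbon without moving C1=C2.

**20 to 18 and 19.** The ester is cut at the acyl C–O bond. In 18 the C9 hydroxyl is the only free secondary one (C5 is silylated, C7 is tertiary), so the aromatic part can arrive late as the purchased acid 19. The forward acylation has to select C9 over C7.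

**18 to 17 to 16 to 15.** The C9–H bond is cut to the β-hydroxy ketone 17, because a hydride tied to the C7 hydroxyl reaches the β face of C9 and gives the α alcohol. 17 comes from 16 by loss of the C7 silyl group, and 16 from the enol silane 15 by protonation at C8. These cuts merge C8 and C9 into one enol ether double bond, which is the group a vinylcyclopropane cycloaddition leaves behind. The forward steps must give the trans ring fusion at C8 and must not let C1=C2 move.

**15 to 13 and 14 (key disconnection).** The bonds C10–C1 and C2–C3 are cut and C3 is joined back to C8 as a cyclopropane. These two bonds flank the only carbons of the seven-membered ring that carry no heteroatom and no stereocentre. Cutting them removes the ring and its alkene together and leaves a cyclopentane-based precursor, 13, that already holds C4, C5 and C7. The alkyne 14 carries a trimethylsilyl cap on the carbon that becomes C2. In the insertion step the larger alkyne substituent stays on the metal-bound carbon, so silicon is sent to C2 and methyl to C1. An alkyne with hydrogen in place of silicon would have methyl as its larger group and would be expected to favour the C2-methyl isomer. Forward, the catalyst must open C8–C3 and not the ring-fusion bond C8–C4.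

**13 to 12 to 10 and 11.** 13 is the enol silane of methyl ketone 12. In 12 the two cyclopropane bonds to C3 are cut, which gives the enone 10 and the one-carbon donor 11. This is the place to cut because the first bond (C3–C4) forms next to the C5 stereocentre, which sends C3 to the α face; C8 follows since a fused cyclopropane must be cis. Forward, a conjugate addition to a tetrasubstituted enone is required.

**10 to 9 to 7.** The C8–C9 bond is cut to the vinyl bromide 7, which becomes the vinyllithium 8 in the forward direction. C8 lies between two fully substituted carbons, so a small, reactive C8 nucleophile and a two-carbon electrophile are the safest partners. 9 is the carbinol that is oxidised to 10.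

**7 to 6 to 5.** The C7–isopropyl bond is cut to the bromo enone 5. On the almost flat cyclopentenone the C5 silyloxy group shields its own face, so the nucleophile enters α and the new hydroxyl is β. 7 is the silyl ether of the adduct 6.

**5 to 3 to 2 to 1.** The C8–Br bond is cut to enone 3, and the C4–methyl bond to the purchased enone 1 through the enol silane 2. 1 supplies C5 with its oxygen in the right absolute configuration, so no resolution is needed.

## Alternatives that were turned down

**Alternative 1:** The disconnection is the C4–C8 bond, undone as a 1,2-shift. The two rings are traced to a cis-decalin in which C4 is still bonded to C9, and that decalin to a Diels–Alder adduct of A2 (thymoquinone) and A3 (isoprene). In the forward key step Et3Al turns the C9 tertiary alcohol of the hydroxy mesylate A4 into an aluminium alkoxide. The C4–C9 bond, antiperiplanar to the C8–O bond, moves to C8 as mesylate leaves; one ring contracts, the other expands, and the dione A1 results.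
- For it: both rings and the quaternary C4 come from one cycloaddition of bulk chemicals. The shift is stereospecific (inversion at C8, retention at C4), so the trans ring fusion follows from the configuration of A4 and not from protonation of an enolate. On this point it is stronger than the chosen route, whose C8 centre is settled by equilibration of ketone 16.
- Against it: A2 is a doubly alkyl-substituted, sluggish dienophile with two different double bonds and two orientations toward A3, and the adduct is racemic unless an asymmetric catalyst for this quinone is found. Three oxygenated carbons in a row (C7, C8, C9) must be set on the decalin with the right relative configuration before the shift can be tried. A1 holds two ketones that must be reduced to opposite faces, the C5 ketone without a directing group, while C9 is again β,γ to the alkene.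
- Comparison: the chosen strategy gives up the stereospecific C8. In exchange it offers an enantiopure start from 1, a single carbonyl group in the end game with a hydroxyl-directed reduction, and a seven-membered ring formed with its alkene in one step from 13.

**Alternative 2:** The C4–C5 bond of the cyclopentane is cut, which leads to the open-chain aldehyde enoate A6; C7, C8 and C9 already carry their oxygens and configurations there. Forward, SmI2 (divalent samarium) in THF with methanol reduces the C5 aldehyde to a ketyl that adds 5-exo to C4, the methyl-bearing β-carbon of the unsaturated ester, and gives the cyclopentanol A5.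
- For it: ketyl–olefin cyclisations of this kind are dependable and create the quaternary C4 and the C5 carbinol in one step. The usual outcome, hydroxyl anti to the ester-bearing arm, is what the target needs (C5 hydroxyl syn to the C4 methyl group). In setting this pair the alternative is at least as good as the conjugate addition of step 8.
- Against it: A6 must be built in a linear, acyclic sequence with three stereocentres, one of them the tertiary C7 silyl ether, and none can lean on a ring. The ketyl must attack a β,β-disubstituted enoate, where pinacol coupling and simple reduction of the aldehyde compete, and the enoate geometry decides C4. A5 is only the five-membered ring; the seven-membered ring with its trisubstituted alkene still has to be closed from the two arms by at least two further C–C bond formations.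
- Comparison: the chosen route is weaker in that its own C4 is made by addition to a crowded enone. It uses the ring of 1 to relay every stereocentre and closes the large ring, alkene included, in the single step from 13 to 15.

**Alternative 3:** The bond cut is C7–C8, so the cyclopentane is removed and the seven-membered ring is kept. The precursor is the diazo ketone A8, a cycloheptenone with the diazo group on C8 and, on the quaternary C4, a side chain that ends in the C7–H bond. Forward, Rh2(OAc)4 (divalent rhodium) releases nitrogen and the C8 carbenoid inserts into that C–H bond; five-membered ring closure gives the bicyclic enone A7.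
- For it: insertion into a tertiary C–H bond activated by an ether oxygen through a five-membered transition state is the most favourable case of this reaction. It goes with retention, so C7 can be fixed in the open chain. It forms the most congested bond of the molecule (C7–C8, next to the quaternary C4) intramolecularly. This is stronger than anything in the chosen route, which builds the same neighbourhood by intermolecular additions (steps 4, 6 and 8).
- Against it: A8 requires a cycloheptenone with a quaternary centre and a side chain carrying the 1,3-related C5 and C7 stereocentres, made without a ring to guide them. The carbenoid has other C–H bonds within reach (the isopropyl methine, the silyl ether groups). A7 has its double bond in conjugation (C10=C1), so it must be moved against the thermodynamic bias to C1=C2 while C9 is still a ketone.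
- Comparison: the chosen strategy has no answer to the congestion at C7–C8 other than step order. Its cycloaddition leaves the alkene non-conjugated from the start, and its stereocentres C5 and C7 are set on a ring.

Key step: step 10

Convention: atoms are numbered as in the target; β is the face of the C4 methyl group, α the opposite face.
Assumption: 1, 14 and 19 are bought as such (19 would otherwise take one operation from 4-hydroxybenzoic acid).

## Route

**Step 1**
Reactants: 1 (R)-4-(tert-butyldimethylsilyloxy)cyclopent-2-en-1-one
Product: 2 [(4R)-4-(tert-butyldimethylsilyloxy)-3-methylcyclopent-1-en-1-yl]oxytrimethylsilane (3,4-trans; methyl anti to the silyloxy group)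
Conditions: Me2CuLi (from MeLi and CuI), TMSCl, THF, −78 °C; Et3N, pentane work-up
Reagents that add atoms: lithium dimethylcuprate, [Li+].C[Cu-]C; chlorotrimethylsilane, C[Si](C)(C)Cl
Why: TMSCl-accelerated cuprate 1,4-addition; the methyl group enters anti to the C5 silyloxy group (the centre it creates at C4 is erased in step 2), and O-silylation fixes the enolate as the C7=C8 enol silane before it can expel the silyloxy group.

**Step 2**
Reactants: 2 [(4R)-4-(tert-butyldimethylsilyloxy)-3-methylcyclopent-1-en-1-yl]oxytrimethylsilane
Product: 3 (R)-4-(tert-butyldimethylsilyloxy)-3-methylcyclopent-2-en-1-one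
Conditions: Pd(OAc)2 (10 mol %), O2 (1 atm), DMSO, rt
Reagents that add atoms: none
Why: Saegusa–Ito dehydrogenation in its catalytic form: Pd(OAc)2 (divalent palladium) binds C8 of the enol silane and β-hydride loss from C4 restores the enone, now with the methyl group on the β-carbon; C5 is not touched.

**Step 3**
Reactants: 3 (R)-4-(tert-butyldimethylsilyloxy)-3-methylcyclopent-2-en-1-one
Product: 5 (R)-2-bromo-4-(tert-butyldimethylsilyloxy)-3-methylcyclopent-2-en-1-one, via dibromide 4 (not isolated)
Conditions: Br2, CH2Cl2, 0 °C; then Et3N, 0 °C to rt
Reagents that add atoms: bromine, BrBr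
Why: Bromination–dehydrobromination of a β-substituted enone: bromine adds across C8=C4, and Et3N removes the acidic C8 hydrogen with loss of the C4 bromide, which leaves the halogen on C8.

**Step 4**
Reactants: 5 (R)-2-bromo-4-(tert-butyldimethylsilyloxy)-3-methylcyclopent-2-en-1-one
Product: 6 (1R,4R)-2-bromo-4-(tert-butyldimethylsilyloxy)-3-methyl-1-(propan-2-yl)cyclopent-2-en-1-ol (hydroxyl cis to the silyloxy group)
Conditions: iPrMgCl, CeCl3, THF, −78 °C; aq NH4Cl
Reagents that add atoms: isopropylmagnesium chloride, CC(C)[Mg]Cl
Why: Organocerium 1,2-addition, chosen because the reagent is weakly basic and should neither enolise C6 (which would expel the silyloxy group) nor reduce the ketone; attack anti to the C5 silyloxy group puts isopropyl on the α face and the new C7 hydroxyl on the β face.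

**Step 5**
Reactants: 6 (1R,4R)-2-bromo-4-(tert-butyldimethylsilyloxy)-3-methyl-1-(propan-2-yl)cyclopent-2-en-1-ol
Product: 7 triethylsilyl ether of 6 (C7 OTES β; C5 OTBS β; bromine on C8)
Conditions: TESOTf, 2,6-lutidine, CH2Cl2, −78 to 0 °C
Reagents that add atoms: triethylsilyl trifluoromethanesulfonate, CC[Si](CC)(CC)OS(=O)(=O)C(F)(F)F
Why: Silyl triflate silylation of a hindered tertiary alcohol; the triethylsilyl group is chosen so that it can later be removed before the secondary TBS ether.

**Step 6**
Reactants: 7 triethylsilyl ether of 6
Product: 9 1-[(3R,5R)-3-(tert-butyldimethylsilyloxy)-2-methyl-5-(propan-2-yl)-5-(triethylsilyloxy)cyclopent-1-en-1-yl]ethan-1-ol (both C9 epimers), via vinyllithium 8 (not isolated)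
Conditions: t-BuLi (2.1 equiv), Et2O, −78 °C; then MeCHO, −78 °C; aq NH4Cl
Reagents that add atoms: acetaldehyde, CC=O
Why: Bromine–lithium exchange followed by 1,2-addition to an aldehyde forms C8–C9; the vinyllithium cannot lose the neighbouring C7 silyloxy group because that would need a cyclic allene. The C9 epimers are not separated since C9 is oxidised next.

**Step 7**
Reactants: 9 1-[(3R,5R)-3-(tert-butyldimethylsilyloxy)-2-methyl-5-(propan-2-yl)-5-(triethylsilyloxy)cyclopent-1-en-1-yl]ethan-1-ol
Product: 10 1-[(3R,5R)-3-(tert-butyldimethylsilyloxy)-2-methyl-5-(propan-2-yl)-5-(triethylsilyloxy)cyclopent-1-en-1-yl]ethan-1-one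
Conditions: Dess–Martin periodinane, CH2Cl2, 0 °C to rt
Reagents that add atoms: none
Why: Dess–Martin oxidation of a secondary allylic alcohol under near-neutral conditions that leave both silyl ethers in place.

**Step 8**
Reactants: 10 1-[(3R,5R)-3-(tert-butyldimethylsilyloxy)-2-methyl-5-(propan-2-yl)-5-(triethylsilyloxy)cyclopent-1-en-1-yl]ethan-1-one; 11 trimethylsulfoxonium iodide
Product: 12 1-acetyl-4β-(tert-butyldimethylsilyloxy)-5β-methyl-2α-(propan-2-yl)-2β-(triethylsilyloxy)bicyclo[3.1.0]hexane (cyclopropane CH2 = C3 on the α face)
Conditions: 11, NaH, DMSO, rt to 50 °C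
Reagents that add atoms: none
Why: Corey–Chaykovsky cyclopropanation: the sulfoxonium ylide adds 1,4 to C4 and the C8 enolate displaces DMSO from C3 (3-exo-tet). The ylide should attack C4 anti to the adjacent C5 silyloxy group, as nucleophiles do with 4-silyloxycyclopentenones, so C3 is α and the C4 methyl β; C8 follows because the fused cyclopropane can only be cis.

**Step 9**
Reactants: 12 1-acetyl-4β-(tert-butyldimethylsilyloxy)-5β-methyl-2α-(propan-2-yl)-2β-(triethylsilyloxy)bicyclo[3.1.0]hexane
Product: 13 1-[1-(tert-butyldimethylsilyloxy)ethenyl]-4β-(tert-butyldimethylsilyloxy)-5β-methyl-2α-(propan-2-yl)-2β-(triethylsilyloxy)bicyclo[3.1.0]hexane (C3 α)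
Conditions: TBSOTf, Et3N, CH2Cl2, 0 °C
Reagents that add atoms: tert-butyldimethylsilyl trifluoromethanesulfonate, CC(C)(C)[Si](C)(C)OS(=O)(=O)C(F)(F)F
Why: Soft enolisation and O-silylation of a methyl ketone; only C10 carries α-hydrogens, so a single enol silane can form.

**Step 10**
Reactants: 13 1-[1-(tert-butyldimethylsilyloxy)ethenyl]-4β-(tert-butyldimethylsilyloxy)-5β-methyl-2α-(propan-2-yl)-2β-(triethylsilyloxy)bicyclo[3.1.0]hexane; 14 trimethyl(prop-1-yn-1-yl)silane
Product: 15 bicyclic cyclohepta-1,4-diene: C8=C9 with OTBS on C9; C1(Me)=C2 with SiMe3 on C2; C4 methyl β; C5 OTBS β; C7 OTES β and isopropyl α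
Conditions: [Rh(CO)2Cl]2 (5 mol %), 14 (3 equiv), ClCH2CH2Cl, 60–80 °C
Reagents that add atoms: none
Why: Proposed new method: [Rh(CO)2Cl]2 (monovalent rhodium) should bind the enol ether double bond of 13 and insert into the C8–C3 cyclopropane bond, giving a metallacycle of trivalent rhodium with an allyl unit C8–C9–C10 and a Rh–C3 σ bond; 14 then inserts into the Rh–C10 bond and reductive elimination joins C2 to C3. The closest known reaction type is the intermolecular (5+2) cycloaddition of 1-alkoxy- and 1-silyloxy-1-vinylcyclopropanes with alkynes under the same catalyst; new here are a cyclopropane fused into a bicyclo[3.1.0]hexane with both ring carbons fully substituted and a silyloxy group on the vinyl carbon instead of the ring carbon. The seven-membered ring closes in the reductive elimination from an eight-membered metallacycle, by C(sp2)–C(sp3) bond formation between C2 and C3. No stereocentre is created: C4 takes no part in any bond that breaks, so the configuration set in step 8 becomes the ring fusion, and C8 turns trigonal. Two selectivities are needed. Cleavage must take C8–C3 and not C8–C4; the primary C3 is far easier for the metal to reach than the quaternary C4, and a metal–carbon bond to C4 would be much more crowded. The alkyne must place its methyl carbon on C10: in the insertion the larger alkyne substituent stays on the metal-bound carbon, away from the forming C–C bond, so the trimethylsilyl group goes to C2 and the methyl group to C1; with hydrogen in place of silicon the methyl group would be the larger one and would be expected to go to C2, which is why the alkyne is silyl-capped.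

**Step 11**
Reactants: 15 bicyclic cyclohepta-1,4-diene enol silane
Product: 16 trans-fused ketone: C9 ketone; C8–H α; C2 SiMe3; C5 OTBS β; C7 OTES β and isopropyl α
Conditions: TBAF, AcOH (1:1), THF, −20 to 0 °C; then DBU (0.2 equiv), CH2Cl2, 0 °C if the C8 epimer is present
Reagents that add atoms: none
Why: Fluoride cleavage of a silyl enol ether with immediate protonation of the enolate at C8; the silyl ether is kept on C7 so that no hydroxyl can deliver the proton to the β face. The α-hydrogen (trans-fused) ketone should be the thermodynamic epimer because C9 then stands cis to the C7 oxygen and not to the isopropyl group, and catalytic DBU should converge any β-hydrogen epimer.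

**Step 12**
Reactants: 16 trans-fused ketone
Product: 17 β-hydroxy ketone: C7 hydroxyl β free; C9 ketone; C8–H α; C2 SiMe3; C5 OTBS β
Conditions: HF·pyridine, pyridine, THF, 0 °C to rt
Reagents that add atoms: none
Why: Buffered fluoride cleavage of the triethylsilyl ether; the hindered secondary TBS ether and the vinylsilane should survive, and the medium is neither basic enough for retro-aldol cleavage nor acidic enough to move the double bond.

**Step 13**
Reactants: 17 β-hydroxy ketone
Product: 18 diol: C7 hydroxyl β; C9 hydroxyl α; C8–H α; C2 SiMe3; C5 OTBS β
Conditions: Me4NBH(OAc)3, MeCN/AcOH, −30 °C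
Reagents that add atoms: none
Why: Evans–Saksena reduction: the C7 hydroxyl exchanges onto boron and the hydride is delivered intramolecularly to the β face of the C9 carbonyl, so the new hydroxyl is α, 1,3-anti to the C7 hydroxyl.

**Step 14**
Reactants: 18 diol; 19 4-(tert-butyldimethylsilyloxy)benzoic acid
Product: 20 C9 4-(tert-butyldimethylsilyloxy)benzoate: C7 hydroxyl β free; C2 SiMe3; C5 OTBS β
Conditions: 19, DCC, DMAP (cat.), CH2Cl2, rt
Reagents that add atoms: none
Why: Steglich esterification; only the secondary C9 hydroxyl is acylated, because the C7 hydroxyl is tertiary and the C5 oxygen is silylated.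

**Step 15**
Reactants: 20 C9 4-(tert-butyldimethylsilyloxy)benzoate with SiMe3 on C2
Product: 21 C9 4-(tert-butyldimethylsilyloxy)benzoate with hydrogen on C2: C1(Me)=C2H; C5 OTBS β; C7 hydroxyl β
Conditions: CF3CO2H, CH2Cl2, 0 °C
Reagents that add atoms: none
Why: Protodesilylation of a vinylsilane: ipso protonation at C2 gives a tertiary cation at C1 that is stabilised by the β-silicon and loses the silyl group, so the double bond stays at C1=C2. Any silyl ether lost here is harmless because step 16 removes them.

**Step 16**
Reactants: 21 C9 4-(tert-butyldimethylsilyloxy)benzoate with hydrogen on C2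
Product: 22 target, CNP0215209.2
Conditions: HF·pyridine, THF, 0 °C to rt
Reagents that add atoms: none
Why: Fluoride cleavage of the secondary alkyl and the aryl TBS ethers under non-basic conditions that spare the ester and give no opening for acyl migration.

## Compound list

1 | (R)-4-(tert-butyldimethylsilyloxy)cyclopent-2-en-1-one | O=C1C=C[C@H](O[Si](C)(C)C(C)(C)C)C1 | starting material
2 | [(4R)-4-(tert-butyldimethylsilyloxy)-3-methylcyclopent-1-en-1-yl]oxytrimethylsilane (3,4-trans) | C[Si](C)(C)OC1=C[C@@H](C)[C@H](O[Si](C)(C)C(C)(C)C)C1 | intermediate
3 | (R)-4-(tert-butyldimethylsilyloxy)-3-methylcyclopent-2-en-1-one | CC1=CC(=O)C[C@H]1O[Si](C)(C)C(C)(C)C | intermediate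
4 | (4R)-2,3-dibromo-4-(tert-butyldimethylsilyloxy)-3-methylcyclopentan-1-one (bromine-bearing centres unassigned) | CC1(Br)C(Br)C(=O)C[C@H]1O[Si](C)(C)C(C)(C)C | intermediate (not isolated)
5 | (R)-2-bromo-4-(tert-butyldimethylsilyloxy)-3-methylcyclopent-2-en-1-one | CC1=C(Br)C(=O)C[C@H]1O[Si](C)(C)C(C)(C)C | intermediate
6 | (1R,4R)-2-bromo-4-(tert-butyldimethylsilyloxy)-3-methyl-1-(propan-2-yl)cyclopent-2-en-1-ol | CC1=C(Br)[C@](O)(C(C)C)C[C@H]1O[Si](C)(C)C(C)(C)C | intermediate
7 | triethylsilyl ether of 6 | CC1=C(Br)[C@](O[Si](CC)(CC)CC)(C(C)C)C[C@H]1O[Si](C)(C)C(C)(C)C | intermediate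
8 | vinyllithium from 7 (lithium on C8) | CC1=C([Li])[C@](O[Si](CC)(CC)CC)(C(C)C)C[C@H]1O[Si](C)(C)C(C)(C)C | intermediate (not isolated)
9 | 1-[(3R,5R)-3-(tert-butyldimethylsilyloxy)-2-methyl-5-(propan-2-yl)-5-(triethylsilyloxy)cyclopent-1-en-1-yl]ethan-1-ol (both C9 epimers) | CC1=C(C(C)O)[C@](O[Si](CC)(CC)CC)(C(C)C)C[C@H]1O[Si](C)(C)C(C)(C)C | intermediate
10 | 1-[(3R,5R)-3-(tert-butyldimethylsilyloxy)-2-methyl-5-(propan-2-yl)-5-(triethylsilyloxy)cyclopent-1-en-1-yl]ethan-1-one | CC1=C(C(C)=O)[C@](O[Si](CC)(CC)CC)(C(C)C)C[C@H]1O[Si](C)(C)C(C)(C)C | intermediate
11 | trimethylsulfoxonium iodide | C[S+](C)(C)=O.[I-] | starting material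
12 | 1-acetyl-4β-(tert-butyldimethylsilyloxy)-5β-methyl-2α-(propan-2-yl)-2β-(triethylsilyloxy)bicyclo[3.1.0]hexane (C3 α) | CC(=O)[C@]12C[C@@]1(C)[C@H](O[Si](C)(C)C(C)(C)C)C[C@@]2(O[Si](CC)(CC)CC)C(C)C | intermediate
13 | 1-[1-(tert-butyldimethylsilyloxy)ethenyl]-4β-(tert-butyldimethylsilyloxy)-5β-methyl-2α-(propan-2-yl)-2β-(triethylsilyloxy)bicyclo[3.1.0]hexane (C3 α) | C=C(O[Si](C)(C)C(C)(C)C)[C@]12C[C@@]1(C)[C@H](O[Si](C)(C)C(C)(C)C)C[C@@]2(O[Si](CC)(CC)CC)C(C)C | intermediate
14 | trimethyl(prop-1-yn-1-yl)silane | CC#C[Si](C)(C)C | starting material
15 | bicyclic cyclohepta-1,4-diene: C9 TBS enol ether (C8=C9); SiMe3 on C2; C5 OTBS β; C7 OTES β, isopropyl α; C4 methyl β | CC1=C([Si](C)(C)C)C[C@@]2(C)[C@H](O[Si](C)(C)C(C)(C)C)C[C@@](O[Si](CC)(CC)CC)(C(C)C)C2=C(O[Si](C)(C)C(C)(C)C)C1 | intermediate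
16 | trans-fused C9 ketone (C8–H α); SiMe3 on C2; C5 OTBS β; C7 OTES β | CC1=C([Si](C)(C)C)C[C@@]2(C)[C@H](O[Si](C)(C)C(C)(C)C)C[C@@](O[Si](CC)(CC)CC)(C(C)C)[C@@H]2C(=O)C1 | intermediate
17 | β-hydroxy ketone: C7 hydroxyl β; C9 ketone; SiMe3 on C2; C5 OTBS β | CC1=C([Si](C)(C)C)C[C@@]2(C)[C@H](O[Si](C)(C)C(C)(C)C)C[C@@](O)(C(C)C)[C@@H]2C(=O)C1 | intermediate
18 | diol: C7 hydroxyl β; C9 hydroxyl α; SiMe3 on C2; C5 OTBS β | CC1=C([Si](C)(C)C)C[C@@]2(C)[C@H](O[Si](C)(C)C(C)(C)C)C[C@@](O)(C(C)C)[C@@H]2[C@@H](O)C1 | intermediate
19 | 4-(tert-butyldimethylsilyloxy)benzoic acid | OC(=O)c1ccc(O[Si](C)(C)C(C)(C)C)cc1 | starting material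
20 | C9 4-(tert-butyldimethylsilyloxy)benzoate; SiMe3 on C2; C5 OTBS β; C7 hydroxyl β | CC1=C([Si](C)(C)C)C[C@@]2(C)[C@H](O[Si](C)(C)C(C)(C)C)C[C@@](O)(C(C)C)[C@@H]2[C@@H](OC(=O)c2ccc(O[Si](C)(C)C(C)(C)C)cc2)C1 | intermediate
21 | C9 4-(tert-butyldimethylsilyloxy)benzoate; hydrogen on C2; C5 OTBS β; C7 hydroxyl β | CC1=CC[C@@]2(C)[C@H](O[Si](C)(C)C(C)(C)C)C[C@@](O)(C(C)C)[C@@H]2[C@@H](OC(=O)c2ccc(O[Si](C)(C)C(C)(C)C)cc2)C1 | intermediate
22 | CNP0215209.2 | CC1=CC[C@@]2(C)[C@H](O)C[C@@](O)(C(C)C)[C@@H]2[C@@H](OC(=O)c2ccc(O)cc2)C1 | target

## Step count and least certain steps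

Total step count: 16. Longest linear sequence: 16 steps (1 to 22); 11, 14 and 19 are purchased and enter in steps 8, 10 and 14.

**Step 10 (key step, proposed new method).** The most likely failure is that the metal does not insert into the cyclopropane. For insertion the vinyl group must turn C10 toward C3, which pushes the C9 silyloxy group against the C7 substituents, and the metal must approach the α face beside the isopropyl group. A second risk is slow insertion of the disubstituted silyl alkyne, which would leave time for the enol silane to decompose on heating. The fallback uses known chemistry, sets out from 10 and comes back at 21. It builds the same cycloheptadiene without a cyclopropane precursor, by tandem cyclopropanation and Cope rearrangement of a vinylcarbenoid with a 2-silyloxydiene (formal (4+3) cycloaddition), and thereby also bypasses step 8. Enone 10 is converted with TBSOTf and Et3N into the cross-conjugated silyl dienol ether F1. Rh2(OAc)4 (divalent rhodium) and methyl 2-diazobut-3-enoate cyclopropanate its C9=C10 bond, and on warming the cis-divinylcyclopropane rearranges, C3 bonding to C4 anti to the C5 silyloxy group, to the C1 methyl ester F2. i-Bu2AlH gives the allylic alcohol F3, which is deoxygenated in one flask (SO3·pyridine; then LiAlH4) to the C1 methyl compound F4. F4 is taken through the conditions of steps 11 to 13, giving the ketone F5, the hydroxy ketone F6 and the diol F7. Esterification of F7 with 19 as in step 14 gives 21 directly, so step 15 is not needed.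

**Step 8.** The acetyl group on the tetrasubstituted double bond is twisted out of conjugation by the C4 methyl group and the quaternary C7, so conjugate addition may be slow. Addition of the ylide to the C9 carbonyl, or expulsion of the C7 silyloxy group from the intermediate enolate, could then compete, and any erosion of facial selectivity would put C3 on the β face. The fallback sets out from 10 and comes back at 12. Corey–Bakshi–Shibata reduction with the (S)-methyl oxazaborolidine and BH3·SMe2 gives the (R)-configured allylic alcohol F8. With the C9 hydrogen eclipsing the ring double bond to avoid strain with the C4 methyl group, the zinc alkoxide of F8 lies on the α face, so Simmons–Smith cyclopropanation (Et2Zn, CH2I2) delivers the methylene there and gives the cyclopropyl carbinol F9. Dess–Martin oxidation of F9 returns 12.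

**Step 11.** Protonation may occur on the wrong face of C8, because both faces are flanked (β by the C4 methyl and the C7 silyloxy group, α by the isopropyl group and the underside of the seven-membered ring). During the base equilibration C1=C2 may move into conjugation with C9, or the C7 silyloxy group may be eliminated. The fallback sets out from 15 and comes back at 18; it sets C8 and C9 together by a syn addition and never passes through a ketone. CsF and PhNTf2 convert the enol silane into the enol triflate F10. Pd(OAc)2, PPh3, HCO2H and Bu3N reduce it to the C8=C9 alkene F11. Hydroboration with BH3·THF from the α face, anti to the C4 methyl and the C7 silyloxy group, followed by NaBO3, places hydrogen on C8 and hydroxyl on C9, both α, in the alcohol F12; the tetrasubstituted vinylsilane is not expected to react. HF·pyridine as in step 12 then gives 18.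

**Step 15.** An acid strong enough to protonate C2 may also shift the trisubstituted double bond, ionise the tertiary C7 alcohol or strip silyl ethers before the vinylsilane has reacted. The fallback sets out from 20 and comes back at 21. N-Iodosuccinimide in hexafluoroisopropanol at 0 °C replaces silicon by iodine at C2 without a protic acid and gives the vinyl iodide F13. Bu3SnH with Pd(PPh3)4 (zerovalent palladium) then exchanges iodine for hydrogen and gives 21.

## Further compounds

F1 | step 10 | TBS dienol ether of 10 (2-silyloxydiene C10=C9(OTBS)–C8=C4) | C=C(O[Si](C)(C)C(C)(C)C)C1=C(C)[C@H](O[Si](C)(C)C(C)(C)C)C[C@@]1(O[Si](CC)(CC)CC)C(C)C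
F2 | step 10 | cycloheptadiene with methyl ester on C1; C9 TBS enol ether; C5 OTBS; C7 OTES | COC(=O)C1=CC[C@@]2(C)[C@H](O[Si](C)(C)C(C)(C)C)C[C@@](O[Si](CC)(CC)CC)(C(C)C)C2=C(O[Si](C)(C)C(C)(C)C)C1
F3 | step 10 | C1 hydroxymethyl cycloheptadiene | OCC1=CC[C@@]2(C)[C@H](O[Si](C)(C)C(C)(C)C)C[C@@](O[Si](CC)(CC)CC)(C(C)C)C2=C(O[Si](C)(C)C(C)(C)C)C1
F4 | step 10 | C1 methyl cycloheptadiene (15 without the C2 silyl group) | CC1=CC[C@@]2(C)[C@H](O[Si](C)(C)C(C)(C)C)C[C@@](O[Si](CC)(CC)CC)(C(C)C)C2=C(O[Si](C)(C)C(C)(C)C)C1
F5 | step 10 | trans-fused C9 ketone (16 without the C2 silyl group) | CC1=CC[C@@]2(C)[C@H](O[Si](C)(C)C(C)(C)C)C[C@@](O[Si](CC)(CC)CC)(C(C)C)[C@@H]2C(=O)C1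
F6 | step 10 | β-hydroxy ketone (17 without the C2 silyl group) | CC1=CC[C@@]2(C)[C@H](O[Si](C)(C)C(C)(C)C)C[C@@](O)(C(C)C)[C@@H]2C(=O)C1
F7 | step 10 | diol (18 without the C2 silyl group) | CC1=CC[C@@]2(C)[C@H](O[Si](C)(C)C(C)(C)C)C[C@@](O)(C(C)C)[C@@H]2[C@@H](O)C1
F8 | step 8 | (R)-configured C9 allylic alcohol (single epimer of 9) | CC1=C([C@@H](C)O)[C@](O[Si](CC)(CC)CC)(C(C)C)C[C@H]1O[Si](C)(C)C(C)(C)C
F9 | step 8 | cyclopropyl carbinol (C9 R; C3 α) | C[C@@H](O)[C@]12C[C@@]1(C)[C@H](O[Si](C)(C)C(C)(C)C)C[C@@]2(O[Si](CC)(CC)CC)C(C)C
F10 | step 11 | C9 enol triflate | CC1=C([Si](C)(C)C)C[C@@]2(C)[C@H](O[Si](C)(C)C(C)(C)C)C[C@@](O[Si](CC)(CC)CC)(C(C)C)C2=C(OS(=O)(=O)C(F)(F)F)C1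
F11 | step 11 | C8=C9 alkene | CC1=C([Si](C)(C)C)C[C@@]2(C)[C@H](O[Si](C)(C)C(C)(C)C)C[C@@](O[Si](CC)(CC)CC)(C(C)C)C2=CC1
F12 | step 11 | C9 α alcohol with C7 OTES (C8–H α) | CC1=C([Si](C)(C)C)C[C@@]2(C)[C@H](O[Si](C)(C)C(C)(C)C)C[C@@](O[Si](CC)(CC)CC)(C(C)C)[C@@H]2[C@@H](O)C1
F13 | step 15 | C2 vinyl iodide of the ester | CC1=C(I)C[C@@]2(C)[C@H](O[Si](C)(C)C(C)(C)C)C[C@@](O)(C(C)C)[C@@H]2[C@@H](OC(=O)c2ccc(O[Si](C)(C)C(C)(C)C)cc2)C1
A1 | alternative 1 | trans-fused hydroazulene C5,C9-dione with free C7 hydroxyl | CC1=CC[C@@]2(C)C(=O)C[C@@](O)(C(C)C)[C@@H]2C(=O)C1
A2 | alternative 1 | thymoquinone | CC1=CC(=O)C(C(C)C)=CC1=O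
A3 | alternative 1 | isoprene | C=CC(C)=C
A4 | alternative 1 | cis-decalin C9 tertiary alcohol C8 mesylate | CC1=CC[C@@]2(C)C(=O)C[C@@](O)(C(C)C)[C@H](OS(C)(=O)=O)[C@@]2(O)C1
A5 | alternative 2 | fully substituted cyclopentanol with ester arm on the quaternary carbon | CCOC(=O)C[C@@]1(C)[C@H](O)C[C@@](O[Si](CC)(CC)CC)(C(C)C)[C@@H]1[C@@H](O[Si](C)(C)C(C)(C)C)CO[Si](C)(C)C(C)(C)C
A6 | alternative 2 | open-chain C5 aldehyde with β-methyl enoate (alkene geometry not fixed) | CCOC(=O)C=C(C)[C@@H]([C@@H](O[Si](C)(C)C(C)(C)C)CO[Si](C)(C)C(C)(C)C)[C@](O[Si](CC)(CC)CC)(C(C)C)CC=O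
A7 | alternative 3 | bicyclic conjugated enone with the C7 tertiary silyl ether | CC1=CC(=O)[C@@H]2[C@@](C)(CC1)[C@H](O[Si](C)(C)C(C)(C)C)C[C@@]2(O[Si](CC)(CC)CC)C(C)C
A8 | alternative 3 | 2-diazocycloheptenone with the C5,C7 side chain on C4 | CC1=CC(=O)C(=[N+]=[N-])[C@@](C)(CC1)[C@H](O[Si](C)(C)C(C)(C)C)C[C@@H](O[Si](CC)(CC)CC)C(C)C
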